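**Retrosynthetic overview**
1. Numbering: C1 = CO2H, C2, then C3(Me)–C4H2–C5(Me) as the carbons of the 1,2-dioxolane, C6, C7(H)(Me), C8–C13, diene C14–C17, Ph. The diene (C14=C15, Horner–Wadsworth–Emmons) and the C8–C9 bond (Wittig, then diimide) come last, because neither would survive cationic peroxide chemistry.
2. Ester C1 and alcohol C8 are the two ends of one temporary ring. They arise by Baeyer–Villiger oxidation and methanolysis of the peroxide-bridged cyclooctanone 13 (temporary C1–C8 bond). Key disconnection: C4–C5 and O–C3 together, since 13 is an isomer of the bridged ozonide 10, which comes from the acyclic 1,5-diketone 9 and H2O2.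
3. Enabling feature: on the dioxolane ring (O1, O2, C3, C4, C5) the arms C2 and C6 are cis. C5 is a ketone-level carbon, C3 with the ring CH2 C4 is a masked methallyl group (a tertiary cation site), and C1 is a carbonyl carbon. Tying C1 to C8 puts C1 and C5 in a 1,5-relation, so both fit into one 6,7,8-trioxabicyclo[3.2.1]octane, whose ether oxygen is then exchanged for C2–C3–C4.
4. Stereochemistry and ring order: only C7 is bought (hemiester 1). The order is δ-lactone 3, then the trioxolane/tetrahydropyran bicycle 10 (C7 sets both bridgeheads), then dioxolane plus cyclooctanone 13 (C5 by inversion, C3 by the bridge), then nine-membered lactone 14, then opened.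

Key step: step 7

Assumption: methyl hydrogen (R)-3-methylglutarate (1) is taken as a purchasable enantiopure building block. Atom numbers in the text are those of the target chain given above.

**Step 1**
Reactants: 1 (3R)-5-methoxy-3-methyl-5-oxopentanoic acid
Product: 3 (4R)-4-methyltetrahydro-2H-pyran-2-one, via hydroxy ester 2 (not isolated)
Conditions: BH3·SMe2 (1.1 equiv), THF, −10 °C → rt; H2O; then TsOH·H2O (5 mol %), CH2Cl2, rt
Reagents that add atoms: none
Why: Borane reduces the free carboxylic acid much faster than the methyl ester (chemoselective acid reduction), and acid-catalysed lactonisation of 2 then closes the six-membered ring; the bought stereocentre C7 is not touched.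

**Step 2**
Reactants: 3 (4R)-4-methyltetrahydro-2H-pyran-2-one
Product: 4 (4R)-6-hydroxy-4-methylhexan-2-one
Conditions: MeLi (1.05 equiv), Et2O/THF, −78 °C; H2O quench at −78 °C
Reagents that add atoms: methyllithium, [Li]C
Why: Mono-addition of an organolithium to a δ-lactone: the lithium hemiketal is stable at −78 °C, so the ketone is released only on quenching and no second addition occurs.

**Step 3**
Reactants: 4 (4R)-6-hydroxy-4-methylhexan-2-one
Product: 5 (3R)-3-methyl-5-oxohexanal
Conditions: Dess–Martin periodinane (1.2 equiv), CH2Cl2, 0 °C → rt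
Reagents that add atoms: none
Why: Dess–Martin oxidation of the primary alcohol (drawn from the open form of the hydroxy ketone/hemiketal equilibrium) runs under neutral conditions that avoid aldol cyclisation of the 1,5-keto aldehyde.

**Step 4**
Reactants: 5 (3R)-3-methyl-5-oxohexanal; 6 2-methylallylboronic acid pinacol ester
Product: 8 (4R)-6-hydroxy-4,8-dimethylnon-8-en-2-one (both C6 epimers), via pinacol borate 7 (not isolated)
Conditions: 6 (1.1 equiv), CH2Cl2, rt; then H2O
Reagents that add atoms: none
Why: Uncatalysed allylboration through a closed six-membered transition state is chemoselective for the aldehyde over the methyl ketone; the new carbinol centre is formed without control because step 5 removes it.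

**Step 5**
Reactants: 8 (4R)-6-hydroxy-4,8-dimethylnon-8-en-2-one
Product: 9 (4S)-4,8-dimethylnon-8-ene-2,6-dione
Conditions: Dess–Martin periodinane (1.3 equiv), pyridine (3 equiv), CH2Cl2, 0 °C
Reagents that add atoms: none
Why: Pyridine-buffered Dess–Martin oxidation turns the homoallylic alcohol into the β,γ-unsaturated ketone without moving the double bond into conjugation (the descriptor at C7 changes only through priorities).

**Step 6**
Reactants: 9 (4S)-4,8-dimethylnon-8-ene-2,6-dione
Product: 10 (1S,3S,5S)-1,3-dimethyl-5-(2-methylprop-2-en-1-yl)-6,7,8-trioxabicyclo[3.2.1]octane (3-methyl equatorial on the tetrahydropyran chair, anti to the O–O bridge)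
Conditions: H2O2 (5 M in Et2O, 1.5 equiv), BF3·OEt2 (0.3 equiv), MeCN, 0 °C → rt
Reagents that add atoms: hydrogen peroxide, OO
Why: Acid-catalysed peroxidative cyclisation of a 1,5-diketone with H2O2 (ozone-free synthesis of bridged ozonides): the bridgeheads C1 and C5 are tied to each other by the bicycle and to C7 by closure through the chair tetrahydropyran that keeps the C7 methyl equatorial, away from the O–O bridge, and the minor axial epimer is removed by chromatography.

**Step 7**
Reactants: 10 (1S,3S,5S)-1,3-dimethyl-5-(2-methylprop-2-en-1-yl)-6,7,8-trioxabicyclo[3.2.1]octane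
Product: 13 (1R,5S,7R)-1,5,7-trimethyl-8,9-dioxabicyclo[5.2.1]decan-3-one, via peroxycarbenium ion 11 (not isolated), via tertiary cation 12 (not isolated)
Conditions: SnCl4 (0.3 equiv), CH2Cl2 (0.01 M), −78 → −40 °C; Et3N quench
Reagents that add atoms: none
Why: Proposed new method: SnCl4 binds the ether oxygen of the 1,2,4-trioxolane ring of 10 and opens its C5–O bond to the ketone-level peroxycarbenium ion 11, the CH2 terminus C4 of the methallyl group on C1 adds to C5 to give the tertiary C3 cation 12, and the peroxide oxygen on C1 moves to C3 while the tin alkoxide folds down to the C1 ketone and frees SnCl4, so the whole event is a catalytic isomerisation. The closest known reaction types are the SnCl4-mediated conversion of ozonides into 1,2-dioxolanes by allyltrimethylsilane and the annulation of peroxycarbenium ions from silylperoxy ketals with 1,1-disubstituted alkenes; the intramolecular version on a bridged ozonide with an unactivated alkene is what is new. The C4–C5 bond closes a seven-membered 1,2-dioxepane ring in the 7-endo-trig mode (it becomes the temporary eight-membered carbocycle once C1–O breaks), and the O–C3 bond closes the five-membered 1,2-dioxolane by transannular capture of the cation, a 1,3-shift of oxygen from C1 to C3. C5 is controlled by topology: the methallyl group sits on bridgehead C1 on the side away from the departing ether oxygen, so the three-carbon bridge C2–C3–C4 can replace the one-atom oxygen bridge only with inversion at C5, which turns the ozonide with equatorial C7 methyl into the (5R,7R) array of the target. C3 is controlled by the ring: a peroxide bridge across positions 1 and 3 of the eight-membered ring can only be cis, so C2 and C6 end up on one face of the dioxolane and both methyl groups on the other. The step needs ionisation at C5–O rather than C1–O and C–C closure faster than proton loss or O–O heterolysis: opening at C1–O is reversible and leads nowhere because C4 would have to close a four-membered ring, the 1,1-disubstituted alkene is held within reach of C5, and high dilution at low temperature without any external nucleophile or carbonyl partner suppresses intermolecular paths.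

**Step 8**
Reactants: 13 (1R,5S,7R)-1,5,7-trimethyl-8,9-dioxabicyclo[5.2.1]decan-3-one
Product: 14 (1R,6S,8R)-1,6,8-trimethyl-4,9,10-trioxabicyclo[6.2.1]undecan-3-one
Conditions: mCPBA (2.5 equiv), CH2Cl2, 0 °C → rt, dark
Reagents that add atoms: 3-chloroperbenzoic acid, O=C(OO)c1cccc(Cl)c1
Why: Baeyer–Villiger oxidation in which C8 should migrate in preference to C2, because C2 is neopentyl-like and carries the electron-withdrawing peroxy-substituted C3 next to it; no stereocentre is touched and the dialkyl peroxide is inert to peracid.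

**Step 9**
Reactants: 14 (1R,6S,8R)-1,6,8-trimethyl-4,9,10-trioxabicyclo[6.2.1]undecan-3-one
Product: 15 methyl 2-[(3R,5R)-5-[(2S)-3-hydroxy-2-methylpropyl]-3,5-dimethyl-1,2-dioxolan-3-yl]acetate
Conditions: K2CO3 (0.2 equiv), MeOH, 0 °C
Reagents that add atoms: methanol, CO
Why: Base-catalysed transesterification (lactone methanolysis) is driven by release of the strain of the bridged nine-membered lactone, and it removes the temporary ring to leave ester C1 and alcohol C8.

**Step 10**
Reactants: 15 methyl 2-[(3R,5R)-5-[(2S)-3-hydroxy-2-methylpropyl]-3,5-dimethyl-1,2-dioxolan-3-yl]acetate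
Product: 16 methyl 2-[(3R,5R)-3,5-dimethyl-5-[(2S)-2-methyl-3-oxopropyl]-1,2-dioxolan-3-yl]acetate
Conditions: Dess–Martin periodinane (1.2 equiv), pyridine, CH2Cl2, 0 °C
Reagents that add atoms: none
Why: Buffered Dess–Martin oxidation gives the α-branched aldehyde without epimerising C7 and without touching the O–O bond; 16 is used at once.

**Step 11**
Reactants: 17 6-bromohexan-1-ol
Product: 18 (6-hydroxyhexyl)triphenylphosphonium bromide
Conditions: PPh3 (1.05 equiv), MeCN, reflux
Reagents that add atoms: triphenylphosphine, c1ccc(cc1)P(c1ccccc1)c1ccccc1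
Why: SN2 quaternisation of triphenylphosphine by a primary bromide, for which the free hydroxyl needs no protection.

**Step 12**
Reactants: 16 methyl 2-[(3R,5R)-3,5-dimethyl-5-[(2S)-2-methyl-3-oxopropyl]-1,2-dioxolan-3-yl]acetate; 18 (6-hydroxyhexyl)triphenylphosphonium bromide
Product: 20 methyl 2-[(3R,5R)-5-[(2S,3Z)-9-hydroxy-2-methylnon-3-en-1-yl]-3,5-dimethyl-1,2-dioxolan-3-yl]acetate, via alkoxide ylide 19 (not isolated)
Conditions: 18 (1.4 equiv), NaN(SiMe3)2 (2.8 equiv), THF, −78 → 0 °C; then 16, −78 → −20 °C; H2O
Reagents that add atoms: none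
Why: Wittig olefination with a non-stabilised ylide (the second equivalent of base only parks the hydroxyl as its alkoxide): addition at −78 °C outruns enolisation so the α-stereocentre C7 is kept, and the Z geometry is irrelevant because step 13 saturates the bond.

**Step 13**
Reactants: 20 methyl 2-[(3R,5R)-5-[(2S,3Z)-9-hydroxy-2-methylnon-3-en-1-yl]-3,5-dimethyl-1,2-dioxolan-3-yl]acetate
Product: 21 methyl 2-[(3R,5R)-5-[(2R)-9-hydroxy-2-methylnonyl]-3,5-dimethyl-1,2-dioxolan-3-yl]acetate
Conditions: 2-nitrobenzenesulfonylhydrazide (excess), Et3N, CH2Cl2, rt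
Reagents that add atoms: none
Why: Diimide reduction transfers H2 to the isolated C=C in a concerted syn fashion and, unlike catalytic hydrogenation, leaves the O–O bond, the ester and the alcohol alone.

**Step 14**
Reactants: 21 methyl 2-[(3R,5R)-5-[(2R)-9-hydroxy-2-methylnonyl]-3,5-dimethyl-1,2-dioxolan-3-yl]acetate
Product: 22 methyl 2-[(3R,5R)-3,5-dimethyl-5-[(2R)-2-methyl-9-oxononyl]-1,2-dioxolan-3-yl]acetate
Conditions: Dess–Martin periodinane (1.2 equiv), pyridine, CH2Cl2, 0 °C
Reagents that add atoms: none
Why: Dess–Martin oxidation of the remote primary alcohol C14 to the aldehyde under conditions already shown compatible with the dioxolane in step 10.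

**Step 15**
Reactants: 22 methyl 2-[(3R,5R)-3,5-dimethyl-5-[(2R)-2-methyl-9-oxononyl]-1,2-dioxolan-3-yl]acetate; 23 diethyl (E)-cinnamylphosphonate
Product: 25 methyl 2-[(3R,5R)-3,5-dimethyl-5-[(2R,9E,11E)-2-methyl-12-phenyldodeca-9,11-dien-1-yl]-1,2-dioxolan-3-yl]acetate, via lithiated phosphonate 24 (not isolated)
Conditions: 23 (1.3 equiv), LiN(SiMe3)2 (1.25 equiv), THF, −78 °C; then 22, −78 → 0 °C; H2O
Reagents that add atoms: none
Why: Horner–Wadsworth–Emmons olefination with the allylic phosphonate anion reacting at its α-carbon should give the new C14=C15 bond E, while the cinnamyl E bond is carried over; the hindered di-tertiary peroxide and the ester tolerate the anion at low temperature.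

**Step 16**
Reactants: 25 methyl 2-[(3R,5R)-3,5-dimethyl-5-[(2R,9E,11E)-2-methyl-12-phenyldodeca-9,11-dien-1-yl]-1,2-dioxolan-3-yl]acetate
Product: 26 2-[(3R,5R)-3,5-dimethyl-5-[(2R,9E,11E)-2-methyl-12-phenyldodeca-9,11-dien-1-yl]-1,2-dioxolan-3-yl]acetic acid
Conditions: LiOH·H2O (3 equiv), THF/MeOH/H2O, 0 °C → rt; then 1 M HCl to pH 3
Reagents that add atoms: lithium hydroxide, [Li+].[OH-]
Why: Saponification of the unhindered methyl ester: C3 and C5 carry no hydrogen for base-induced peroxide fragmentation and β-elimination from the carboxylate is slow, so the dioxolane, the diene and all three stereocentres survive.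

**Compound list**
1 | (3R)-5-methoxy-3-methyl-5-oxopentanoic acid (methyl hydrogen (R)-3-methylglutarate) | COC(=O)C[C@H](C)CC(=O)O | starting material
2 | methyl (3R)-5-hydroxy-3-methylpentanoate | COC(=O)C[C@H](C)CCO | intermediate
3 | (4R)-4-methyltetrahydro-2H-pyran-2-one | O=C1C[C@H](C)CCO1 | intermediate
4 | (4R)-6-hydroxy-4-methylhexan-2-one | CC(=O)C[C@H](C)CCO | intermediate
5 | (3R)-3-methyl-5-oxohexanal | CC(=O)C[C@H](C)CC=O | intermediate
6 | 2-methylallylboronic acid pinacol ester | C=C(C)CB1OC(C)(C)C(C)(C)O1 | starting material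
7 | pinacol borate of 8 | CC(=O)C[C@H](C)CC(CC(C)=C)OB1OC(C)(C)C(C)(C)O1 | intermediate
8 | (4R)-6-hydroxy-4,8-dimethylnon-8-en-2-one (both C6 epimers) | CC(=O)C[C@H](C)CC(O)CC(C)=C | intermediate
9 | (4S)-4,8-dimethylnon-8-ene-2,6-dione | CC(=O)C[C@H](C)CC(=O)CC(C)=C | intermediate
10 | (1S,3S,5S)-1,3-dimethyl-5-(2-methylprop-2-en-1-yl)-6,7,8-trioxabicyclo[3.2.1]octane | C[C@@]12C[C@H](C)C[C@@](CC(C)=C)(OO1)O2 | intermediate
11 | SnCl4-bound seven-membered peroxycarbenium ion (C5=O+–O–C1, tin alkoxide on C1) | CC1=[O+]O[C@](O[Sn-](Cl)(Cl)(Cl)Cl)(CC(C)=C)C[C@@H](C)C1 | intermediate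
12 | SnCl4-bound 9,10-dioxabicyclo[3.3.2]decyl tertiary cation (cation at C3) | C[C+]1C[C@@]2(C)C[C@H](C)C[C@@](O[Sn-](Cl)(Cl)(Cl)Cl)(C1)OO2 | intermediate
13 | (1R,5S,7R)-1,5,7-trimethyl-8,9-dioxabicyclo[5.2.1]decan-3-one | C[C@H]1C[C@]2(C)C[C@](C)(CC(=O)C1)OO2 | intermediate
14 | (1R,6S,8R)-1,6,8-trimethyl-4,9,10-trioxabicyclo[6.2.1]undecan-3-one | C[C@H]1C[C@]2(C)C[C@](C)(CC(=O)OC1)OO2 | intermediate
15 | methyl 2-[(3R,5R)-5-[(2S)-3-hydroxy-2-methylpropyl]-3,5-dimethyl-1,2-dioxolan-3-yl]acetate | C[C@H](CO)C[C@]1(C)C[C@](C)(CC(=O)OC)OO1 | intermediate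
16 | methyl 2-[(3R,5R)-3,5-dimethyl-5-[(2S)-2-methyl-3-oxopropyl]-1,2-dioxolan-3-yl]acetate | C[C@H](C=O)C[C@]1(C)C[C@](C)(CC(=O)OC)OO1 | intermediate
17 | 6-bromohexan-1-ol | OCCCCCCBr | starting material
18 | (6-hydroxyhexyl)triphenylphosphonium bromide | OCCCCCC[P+](c1ccccc1)(c1ccccc1)c1ccccc1.[Br-] | intermediate
19 | sodium alkoxide ylide from 18 | [Na+].[O-]CCCCCC=P(c1ccccc1)(c1ccccc1)c1ccccc1 | intermediate
20 | methyl 2-[(3R,5R)-5-[(2S,3Z)-9-hydroxy-2-methylnon-3-en-1-yl]-3,5-dimethyl-1,2-dioxolan-3-yl]acetate | C[C@H](/C=C\CCCCCO)C[C@]1(C)C[C@](C)(CC(=O)OC)OO1 | intermediate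
21 | methyl 2-[(3R,5R)-5-[(2R)-9-hydroxy-2-methylnonyl]-3,5-dimethyl-1,2-dioxolan-3-yl]acetate | C[C@H](CCCCCCCO)C[C@]1(C)C[C@](C)(CC(=O)OC)OO1 | intermediate
22 | methyl 2-[(3R,5R)-3,5-dimethyl-5-[(2R)-2-methyl-9-oxononyl]-1,2-dioxolan-3-yl]acetate | C[C@H](CCCCCCC=O)C[C@]1(C)C[C@](C)(CC(=O)OC)OO1 | intermediate
23 | diethyl (E)-cinnamylphosphonate | CCOP(=O)(C/C=C/c1ccccc1)OCC | starting material
24 | lithiated diethyl (E)-cinnamylphosphonate | [Li+].CCOP(=O)(OCC)[CH-]/C=C/c1ccccc1 | intermediate
25 | methyl 2-[(3R,5R)-3,5-dimethyl-5-[(2R,9E,11E)-2-methyl-12-phenyldodeca-9,11-dien-1-yl]-1,2-dioxolan-3-yl]acetate | C[C@H](CCCCCC/C=C/C=C/c1ccccc1)C[C@]1(C)C[C@](C)(CC(=O)OC)OO1 | intermediate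
26 | 2-[(3R,5R)-3,5-dimethyl-5-[(2R,9E,11E)-2-methyl-12-phenyldodeca-9,11-dien-1-yl]-1,2-dioxolan-3-yl]acetic acid | C[C@H](CCCCCC/C=C/C=C/c1ccccc1)C[C@]1(C)C[C@](C)(CC(=O)O)OO1 | target

Total step count: 16. Longest linear sequence: 15 (steps 1–10 and 12–16).

**Steps most likely to fail**

**Step 7.** After ionisation of the ozonide, proton loss from the C3 cation, O–O heterolysis with alkyl migration, or simple reclosure to 10 may outrun the ring closure. The fallback is the known intermolecular annulation of a silylperoxy ketal with a 1,1-disubstituted alkene, with the chain built first. It sets out from 5 and comes back at 21.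

- 5-Bromopentan-1-ol and PPh3 give (5-hydroxypentyl)triphenylphosphonium bromide F1.
- NaN(SiMe3)2 (2 equiv) turns it into the sodium alkoxide ylide F2, which olefinates the aldehyde of 5 at −78 °C to (4R,6Z)-11-hydroxy-4-methylundec-6-en-2-one F3.
- H2 over Pd/C gives (4R)-11-hydroxy-4-methylundecan-2-one F4, and Ac2O/pyridine gives (8R)-8-methyl-10-oxoundecyl acetate F5.
- H2O2, HC(OMe)3, MeOH and catalytic TsOH give (8R)-10-hydroperoxy-10-methoxy-8-methylundecyl acetate F6.
- Et3SiCl/imidazole gives (8R)-10-methoxy-8-methyl-10-(triethylsilylperoxy)undecyl acetate F7.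
- SnCl4 and methyl 3-methylbut-3-enoate in CH2Cl2 at −78 °C give the 1,2-dioxolane as a mixture of diastereomers. From it methyl 2-[(3R,5R)-5-[(2R)-9-acetoxy-2-methylnonyl]-3,5-dimethyl-1,2-dioxolan-3-yl]acetate F8 is separated by chromatography.
- K2CO3/MeOH removes the acetate and gives 21.

Control of C3 and C5 is given up in exchange for established chemistry.

**Step 6.** Acid may move the β,γ-double bond into conjugation or trigger aldol cyclisation of the 1,5-diketone, and the facial selectivity of the closure (C7 methyl equatorial against axial) may be poor. The fallback builds the ozonide with ozone from a carbocycle. It sets out from 9 and comes back at 10. Intramolecular McMurry coupling of 9 (TiCl3(DME)1.5, Zn–Cu couple, DME, reflux; low-valent titanium) gives (4S)-1,4-dimethyl-2-(2-methylprop-2-en-1-yl)cyclopent-1-ene F9. One equivalent of O3 in pentane/CH2Cl2 at −78 °C attacks the tetrasubstituted ring alkene first. The carbonyl oxide and the ketone so formed are held in a 1,5-relation and recombine to 10 under neutral conditions.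

**Step 8.** Regioselectivity of migration (C2 against C8) may be poor, or the peracid may add sluggishly to the medium-ring ketone. The fallback cleaves the C1–C8 bond through an enol ether. It sets out from 13 and comes back at 16. Kinetic deprotonation at the less hindered C8 with LiN(iPr)2 in the presence of Me3SiCl (THF, −78 °C) gives the C1=C8 trimethylsilyl enol ether of 13 F10. O3 followed by Me2S and aqueous work-up gives 2-[(3R,5R)-3,5-dimethyl-5-[(2S)-2-methyl-3-oxopropyl]-1,2-dioxolan-3-yl]acetic acid F11. Me3SiCHN2 in toluene/MeOH esterifies it to 16.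

**Further compounds**
F1 | step 7 | (5-hydroxypentyl)triphenylphosphonium bromide | OCCCCC[P+](c1ccccc1)(c1ccccc1)c1ccccc1.[Br-]
F2 | step 7 | sodium alkoxide ylide from F1 | [Na+].[O-]CCCCC=P(c1ccccc1)(c1ccccc1)c1ccccc1
F3 | step 7 | (4R,6Z)-11-hydroxy-4-methylundec-6-en-2-one | CC(=O)C[C@H](C)C/C=C\CCCCO
F4 | step 7 | (4R)-11-hydroxy-4-methylundecan-2-one | CC(=O)C[C@H](C)CCCCCCCO
F5 | step 7 | (8R)-8-methyl-10-oxoundecyl acetate | CC(=O)C[C@H](C)CCCCCCCOC(C)=O
F6 | step 7 | (8R)-10-hydroperoxy-10-methoxy-8-methylundecyl acetate (both C10 epimers) | COC(C)(OO)C[C@H](C)CCCCCCCOC(C)=O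
F7 | step 7 | (8R)-10-methoxy-8-methyl-10-(triethylsilylperoxy)undecyl acetate (both C10 epimers) | COC(C)(OO[Si](CC)(CC)CC)C[C@H](C)CCCCCCCOC(C)=O
F8 | step 7 | methyl 2-[(3R,5R)-5-[(2R)-9-acetoxy-2-methylnonyl]-3,5-dimethyl-1,2-dioxolan-3-yl]acetate | C[C@H](CCCCCCCOC(C)=O)C[C@]1(C)C[C@](C)(CC(=O)OC)OO1
F9 | step 6 | (4S)-1,4-dimethyl-2-(2-methylprop-2-en-1-yl)cyclopent-1-ene | CC1=C(CC(C)=C)C[C@@H](C)C1
F10 | step 8 | C1=C8 trimethylsilyl enol ether of 13 (ring-cis double bond) | C[C@H]1C[C@]2(C)C[C@](C)(C/C(O[Si](C)(C)C)=C\1)OO2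
F11 | step 8 | 2-[(3R,5R)-3,5-dimethyl-5-[(2S)-2-methyl-3-oxopropyl]-1,2-dioxolan-3-yl]acetic acid | C[C@H](C=O)C[C@]1(C)C[C@](C)(CC(=O)O)OO1
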